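Look for slowness in these runs and you find a stop instead.

| flask | X | D | Z | L | remark | time |
|---|---|---|---|---|---|---|
| teal | 1 M | 1 M | 0.30 equiv | 0.2 mol% | run made earlier |  |
| ochre | 1 M | 1 M | 0.45 equiv | 0.2 mol% | run made earlier |  |
| green | 0.50 M | 0.50 M | 0.60 equiv | 0.2 mol% | run made earlier |  |
| flask | 1.0 M | 1.0 M | 0.600 equiv | 0.2 mol% |  | 8.0 h |

- teal (time / h: X / %, D / %): 1.00: 40.1, 48.0; 2.50: 39.3, 47.6; 3.00: 39.5, 48.0; 5.00: 39.6, 48.2; 6.00: 39.1, 48.0; 8.00: 39.7, 47.8
- ochre (time / h: X / %, D / %): 0.667: 38.6, 47.1; 1.00: 36.7, 47.3; 1.33: 36.1, 47.1; 2.50: 36.1, 47.1; 3.00: 35.4, 46.5; 5.00: 35.8, 47.1; 8.00: 35.8, 47.2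
- green (time / h: X / %, D / %): 0.667: 42.6, 49.0; 2.00: 40.8, 48.6; 4.00: 40.1, 48.9; 6.00: 41.0, 48.2; 8.00: 40.5, 48.4

(each reading ± 0.3 percentage points)

- L is single-handed; X and D are mirror images of each other, charged as a racemate, each of them at the stated concentration
- given per volume of solution although it is solid: Z
- at the start none of Z is in solution
- an excess is below zero if the other one leads

- part of the X and D charged together that has reacted at 8.0 h
- excess of Q over E in the product at 8.0 h
- excess of D over X among what is left of the two at 8.0 h

The ladder has two rungs. On the first, the runs move: teal is flat by 1.00 h, ochre by 1.33 h, green by 2.00 h. On the second, which reaches 8.0 h, teal's X shifts by 0.4 percentage points against a scatter of 0.3 points. So picture the flask at its asked time as stopped, and ask of one molecule whether it was taken before the stop.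

X and D start level and meet the same surroundings in one flask. If each goes by a step first order in itself, their chances stay tied however the surroundings change. Ochre's last readings give 5.80 for s, the selectivity factor: the logarithm of X's surviving share divided by that of D's. This is a loose reading: D stands 2.8 points below its charge, against a scatter of 0.3 points.

For the flask, my own reckoning steps X down from ochre by the fall from teal to ochre, to 31.9%. Then s puts D at 46.3%, so c is 21.8%, eP 66.1% and eS 18.4%.

The forecast gives 20.8%, 65.5% and 17.2%, and says “Selectivity from ln(X remaining)/ln(D remaining) gives s ≈ 5.6–6.5, so about 5.8”. Its c lies below mine.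

The flask gives 20.3%, 65.9% and 16.8%, so the forecast held on all counts.

    G + L + X → L + Q (k = 0.694 /M²/s)
    G + L + D → L + E (k = 0.121 /M²/s)
    Z ⇌ G, rate k3*(cs3 - [G]) while solid is left; crystals form when [G] > cs3 (solubility = 0.520 M, k = 7.89 × 10⁻⁴ /s)
    L → J (k = 6.15 × 10⁻⁴ /s)

Put the flask's surviving share of X, 66%, through s and you get 93.1% for D, where the flask shows 93%. The neighbouring flask, with 0.12 mol% of L, reaches a lower c of 15.4% and keeps 74% of its X. The same s turns that into 95.0% of D, where the neighbour shows 95%. It also gives an eP of 67.7%, where the neighbour shows 67.2%.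

(The numbers in the tables were generated by integration with constants of no real substance, noise included.)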